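At early times the enzyme can make target at up to 18.2 mM h⁻¹, faster than over-reaction removes it at the solubility, 1.08 mM h⁻¹, so dissolved target can pass 0.95 mM and crystals can form.

    second substrate + starting complex ⇌ ternary complex (K1 = 250 M⁻¹, k1 = 24700 M⁻¹ s⁻¹)
    target → over-reaction product (k2 = 1.14 h⁻¹)
    crystals ⇌ target, rate k3*(cs3 - [target]) while solid is left; crystals form when [target] > cs3 (cs3 = 0.95 mM, k3 = 9.35 h⁻¹)
    starting material + enzyme ⇌ starting complex (K4 = 136 M⁻¹, k4 = 1.55 × 10⁵ M⁻¹ s⁻¹)
    ternary complex → enzyme + target (k5 = 95600 h⁻¹)

| flask | starting material | second substrate | enzyme | time |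
|---|---|---|---|---|
| maple | 0.011 M | 0.00600 M | 0.19 µM | 2.0 h |
| ash | 0.011 M | 0.0120 M | 0.19 µM | 2.0 h |
| oak | 0.011 M | 0.0250 M | 0.19 µM | 2.0 h |
| birch | 0.011 M | 0.0500 M | 0.19 µM | 2.0 h |
| cedar | 0.011 M | 0.100 M | 0.19 µM | 2.0 h |

- [target] (only what is free in solution) at the end for maple, ash, oak, birch, cedar, in this order
- how the row runs (rises all the way / falls all the way / rises, then falls / falls, then rises / hardly changes)

- amounts and yields of target count crystals too
- given per volume of solution although it is solid: crystals
- the concentration of target that is asked is that of its free form alone
- "hardly changes" means that all values lie within two and a half points (for a concentration: within two and a half percent of the largest)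
- run time (maple): 2.0 h

My reckoning rests on the balance of dissolved target while crystals stand, and that balance holds two half-lives. Over-reaction has 0.61 h, and exchange with the crystals has 0.0741 h, shorter by a factor of 8.23. Once the enzyme stops feeding it, c(target) rests where dissolution just replaces over-reaction: the floor, the solubility times k3 over the sum of k2 and k3, 0.847 mM. Any production still running lifts c(target) above the floor by its rate divided by that sum, 10.5 h⁻¹. At the floor, over-reaction drains 0.965 mM h⁻¹, or 1.93 mM over 2.0 h, less than the smaller charge of maple, 0.00600 M, so crystals can outlast the run. In maple the second substrate is the limiting reagent; in ash, starting material is. My reckoning stops there, for it does not say in which flasks production has ended by 2.0 h.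

The forecast gives 0.9 mM, 0.96 mM, 0.85 mM, 0.847 mM and 0.847 mM, so the row rises, then falls, since “oak, birch and cedar have already used up the starting material and sit on the floor”.

The flasks give 0.902 mM, 0.972 mM, 0.850 mM, 0.847 mM and 0.847 mM: the row rises, then falls, turning at 0.012 M, with ash higher than its neighbours. In oak, at 2.00 h, ternary complex is 0.0840% of the catalyst, and c(target) stands level with the floor. In ash, ternary complex is still 6.39% of the catalyst, and the reading stands 0.125 mM above the floor, which, multiplied by 10.5 h⁻¹, reads as production of 1.31 mM h⁻¹.

The numbers were drawn at random within sensible limits; the run is a simulation.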